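Late in a run the excess is a record: by the proposed steps no product is taken back, so the end of a flask holds the sum of what each temperature stage laid down.

all flasks: left-handed substrate 0.25 M; right-handed substrate 0.25 M; free catalyst 5.8 mM
- alpha: coupling partner 0.12 M; temperature −5 °C; run made earlier
- delta: coupling partner 0.50 M; temperature 15 °C; run made earlier
- blue: coupling partner 0.250 M; at 0 °C throughout; time 5.0 h
- grey: coupling partner 0.250 M; at 0 °C until 50 min, from then on at 30 °C; time 1.5 h

| run | time / min | left-handed product / % | right-handed product / % |
|---|---|---|---|
| alpha | 25.0 | 0.8 | 2.3 |
| alpha | 50.0 | 0 | 1.1 |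
| alpha | 80.0 | 0.9 | 2.2 |
| alpha | 120 | 1.8 | 0.6 |
| delta | 8.00 | 3.5 | 2.2 |
| delta | 20.0 | 5.6 | 7.3 |
| delta | 40.0 | 8.4 | 11.1 |
| delta | 60.0 | 12.5 | 15.5 |

(readings scatter by 1 percentage point)

- free catalyst is single-handed; left-handed substrate and right-handed substrate are mirror images of each other, charged as a racemate, each of them at the stated concentration
- steps that have been proposed: free catalyst + left-handed substrate <-> catalyst intermediate A; free catalyst + right-handed substrate <-> catalyst intermediate B; coupling partner + catalyst intermediate A -> free catalyst + left-handed product; coupling partner + catalyst intermediate B -> free catalyst + right-handed product; left-handed substrate <-> right-handed substrate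
- an excess is the difference of the two amounts in percent of their sum
- an excess is below zero if the other one leads

- which of the two ends with the higher excess of left-handed product over right-handed product ("neither" if they lie within 2 percentage points) (blue / grey / neither)
- excess of left-handed product over right-handed product at the end, blue
- excess of left-handed product over right-handed product at the end, grey

Note for the bench. Blue stays cold and grey is warmed, so each stage must be priced. Pooled readings put right-handed over left-handed product (the selectivity factor) at 1.77 in alpha and 1.20 in delta. The last readings, per minute and per molar partner, make delta faster by a factor 5.60. Alpha stands close to its scatter, so this note's own reckoning, with logarithms straight in temperature, is rough: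

Excess at 0 °C: −23.3%; at 30 °C: 5.24%

Grey's product: cold 3.20%, warm 34.0%

Warm share = warm / (cold + warm) = 91.4%

The warm share, the part of the end product made after the change of temperature, weights grey to 2.78%, while blue stays near −23.3%. In this reckoning, grey's warm stage makes product 13.3 times as fast as its cold stage.

The forecast differs: neither, with blue −10% and grey −9%, holding that “A small selectivity barely changes with temperature”.

The flask gives grey: blue −32.2%, grey 4.43%.

    free catalyst + left-handed substrate ⇌ catalyst intermediate A (K = 0.860 L mol⁻¹, k = 41.0 L mol⁻¹ min⁻¹, Ea = 36.0 kJ mol⁻¹, ΔH = 9.00 kJ mol⁻¹)
    free catalyst + right-handed substrate ⇌ catalyst intermediate B (K = 3.50 L mol⁻¹, k = 62.0 L mol⁻¹ min⁻¹, Ea = 41.0 kJ mol⁻¹, ΔH = −16.0 kJ mol⁻¹)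
    coupling partner + catalyst intermediate A → free catalyst + left-handed product (k = 1.00 L mol⁻¹ min⁻¹, Ea = 56.0 kJ mol⁻¹)
    coupling partner + catalyst intermediate B → free catalyst + right-handed product (k = 0.490 L mol⁻¹ min⁻¹, Ea = 60.0 kJ mol⁻¹)
    left-handed substrate ⇌ right-handed substrate (k = 0.0110 min⁻¹, Ea = 92.0 kJ mol⁻¹)
    (constants at 0 °C)

From the cold stage to the warm one in grey, left-handed product came on, on average, 11.9 times as fast, right-handed product 4.89 times. The warm share stands at 85.3%.

In the neighbour with 0.62 M of coupling partner, the reckoning scales both stages alike, so the warm share stays and the excess should stay near grey's. The computed excess there is 3.22%.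

The runs are calculated for an exercise; the scatter is artificial.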